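The numbers were drawn at random within sensible limits; no experiment stands behind them.

If the target from this flask has to be named within the hour, we begin from its recipe and its steps.

starting material 0.80 M; coupling partner 0.400 M; protic impurity 0.0400 M; time 25 h

    starting material → intermediate (k1 = 0.010 /s)
    crystals ⇌ target, rate k2*(cs2 - [target]) while solid is left; crystals form when [target] > cs2 (cs2 = 0.59 M, k2 = 0.0097 /s)
    coupling partner + intermediate → target (k3 = 0.0075 /M/s)
    starting material + intermediate → side product (k4 = 0.0014 /M/s)
    starting material + protic impurity → quenched substrate (k5 = 0.028 /M/s)

- a species is counted by the starting material in it: one side product counts as two
- amounts and yields of target count crystals too
- given per volume of solution although it is solid: crystals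
- the reaction counts as stopped when no species that holds the starting material changes by six tenths of a point or more over the second half of the time
- run time (flask): 25 h

1. which holds at 25 h: what has brought the reaction to rest, or that it has not come to rest (it is still moving / all of the starting material has reacted)
2. the target standing at 25 h, as a percentage of the starting material charged
3. the intermediate standing at 25 h, as a percentage of the starting material charged

We count turnovers: a step's first-order rate on a species, multiplied by the time on hand. The starting material passes to intermediate at 0.010 /s, so the run holds 900 turnovers of it, and we expect this end: all of the starting material has reacted. The starting material charged exceeds the coupling partner by 0.400 M, and with that much as intermediate the partner gets 270 turnovers. So the coupling partner, charged at less than the starting material, is the limiting reagent, and we name the partner ceiling: coupling partner charged over starting material charged, 50.0 %. We commit to 50.0 % of target. Its concentration, 0.400 M, is less than the solubility 0.59 M, so we expect no crystals.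

The intermediate is what the other steps leave. During the life of the starting material the protic impurity gets 2.24 turnovers, which puts 4.47 % into quenched substrate. With the intermediate undrained, the side product would hold 11.2 %, leaving 34.3 % as intermediate.

That side product is the weak link: we reckoned it with no coupling, yet coupling runs while the starting material lasts. Holding the partner at its charge adds 0.00300 /s to the 0.010 /s in the denominator, so the side product falls to 8.62 % and the intermediate rises to 36.9 %.

The forecast gives all of the starting material has reacted, 50 % of target and 38.7 % of intermediate, more intermediate than ours, holding that “nothing can consume it once the partner and starting material are gone”. The simulation gives all of the starting material has reacted, 50.0 % of target and 38.1 % of intermediate.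

In this flask at 0.0178 h, the intermediate goes to target 4.9 times as fast as to side product, and half of the coupling turnover is done by 0.0694 h, far less than the run time. At the end 0 % of the coupling partner is left, and the side product reads 7.55 %. The target reading shifts by its margin at 0.728 M or 0.889 M of starting material.

In the neighbour flask with 1.4 M of starting material, the partner ceiling gives 28.6 %. That flask reads 28.6 % of target, with 0 % of its coupling partner left.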